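Ring B (C5–C10 of the spiro[4.5]decene core; C1–C4 belong to ring A) is closed last at C6–C7. The step exploits that C6 is a neopentyl CH2 on the quaternary spiro carbon C5 and that C7 is the β-carbon of the C7=C8(Me)–C9(O) unit. In the precursor, a ring A cyclopentane carrying CH2I and an isopropenyl ketone arm on C5, the C6 radical adds 6-endo to the enone and forms the cyclohexanone in one operation. Ring A comes from cis,trans-nepetalactone: hydrogenation sets the side-chain methine, prenylation of the cis-fused lactone enolate sets C5, and the lactone carbonyl becomes C6.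

Key step: step 10

Assumption: (4aS,7S,7aR)-nepetalactone, the main constituent of commercial catnip oil, is taken as a purchasable chiral-pool material; C1–C10 denote the spiro[4.5]decane atoms of the target.

Step 1
Reactants: 1 (4aS,7S,7aR)-nepetalactone
Product: 2 (4S,4aR,7S,7aR)-dihydronepetalactone
Conditions: H2 (1 atm), 10% Pd/C, EtOAc, rt
Reagents that add atoms: none
Why: Heterogeneous hydrogenation of the enol-ether alkene should deliver hydrogen to the convex face of the cis-fused bicycle, which sets the (4S) methyl-bearing carbon that becomes the side-chain methine next to C1.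

Step 2
Reactants: 2 (4S,4aR,7S,7aR)-dihydronepetalactone; 3 prenyl bromide
Product: 5 (4S,4aR,7S,7aR)-4,7-dimethyl-7a-(3-methylbut-2-en-1-yl)hexahydrocyclopenta[c]pyran-1(3H)-one, via lithium enolate 4 (not isolated)
Conditions: LiN(iPr)2, THF, −78 °C; then 3, DMPU, −78 → 0 °C
Reagents that add atoms: none
Why: Lactone enolate C-alkylation (SN2) in which the allylic bromide should enter on the convex face of the bicyclic enolate, keeping the cis ring fusion, so that the new quaternary carbon (later C5) carries the prenyl arm cis to the ring methyl and the carbonyl carbon (later C6) cis to the side-chain arm.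

Step 3
Reactants: 5 prenylated lactone
Product: 6 (S)-2-[(1R,2R,3S)-2-(hydroxymethyl)-3-methyl-2-(3-methylbut-2-en-1-yl)cyclopentyl]propan-1-ol
Conditions: LiAlH4, THF, 0 °C → reflux; then H2O, 15% aq. NaOH
Reagents that add atoms: none
Why: Hydride reduction of the lactone to the 1,5-diol; no stereocentre is affected.

Step 4
Reactants: 6 diol
Product: 7 (1R,2R,3S)-2-(iodomethyl)-1-[(S)-1-iodopropan-2-yl]-3-methyl-2-(3-methylbut-2-en-1-yl)cyclopentane
Conditions: PPh3, I2, imidazole, toluene, 0 → 90 °C
Reagents that add atoms: iodine, II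
Why: Appel iodination of both primary alcohols through alkoxyphosphonium ions; excess reagent and heat should drive the SN2 displacement at the neopentyl carbon, which can neither eliminate nor ionise easily.

Step 5
Reactants: 8 (R)-3-bromo-2-methylpropan-1-ol
Product: 9 (R)-(3-bromo-2-methylpropoxy)(tert-butyl)dimethylsilane
Conditions: TBSCl, imidazole, CH2Cl2, rt
Reagents that add atoms: tert-butyldimethylsilyl chloride, CC(C)(C)[Si](C)(C)Cl
Why: Standard silyl ether protection of the primary alcohol.

Step 6
Reactants: 9 (R)-(3-bromo-2-methylpropoxy)(tert-butyl)dimethylsilane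
Product: 11 (S)-4-((tert-butyldimethylsilyl)oxy)-3-methylbutan-1-ol, via Grignard reagent 10 (not isolated)
Conditions: Mg, THF, 40 °C; then (CH2O)n, 0 °C → rt; aq. NH4Cl
Reagents that add atoms: formaldehyde (as paraformaldehyde), C=O
Why: Grignard formation and 1,2-addition to formaldehyde give the one-carbon homologue; the stereocentre is not involved (its descriptor changes from R to S by priority only).

Step 7
Reactants: 11 (S)-4-((tert-butyldimethylsilyl)oxy)-3-methylbutan-1-ol
Product: 12 (S)-(4-bromo-2-methylbutoxy)(tert-butyl)dimethylsilane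
Conditions: CBr4, PPh3, imidazole, CH2Cl2, 0 °C
Reagents that add atoms: carbon tetrabromide, BrC(Br)(Br)Br
Why: Appel bromination of the primary alcohol, with imidazole buffering the silyl ether.

Step 8
Reactants: 7 diiodide; 12 (S)-(4-bromo-2-methylbutoxy)(tert-butyl)dimethylsilane
Product: 15 (2S,6R)-6-[(1R,2R,3S)-2-(iodomethyl)-3-methyl-2-(3-methylbut-2-en-1-yl)cyclopentyl]-2-methylheptan-1-ol, via Grignard reagent 13 (not isolated), via silyl ether 14 (not isolated)
Conditions: 12, Mg, THF, 40 °C; then 7, Li2CuCl4 (5 mol%), THF, −30 → 0 °C; then 1 M HCl, MeOH, rt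
Reagents that add atoms: none
Why: Copper-catalysed Grignard cross-coupling (SN2-type at carbon) should occur only at the unhindered primary iodide, the neopentyl iodide being inert, and the acid work-up removes the silyl group; the (2S) chain centre is carried in unchanged.

Step 9
Reactants: 15 iodo alcohol
Product: 17 (2S,6R)-6-[(1R,2R,3S)-2-(iodomethyl)-3-methyl-2-(3-methyl-2-oxobut-3-en-1-yl)cyclopentyl]-2-methylheptyl acetate, via allylic hydroperoxide 16 (not isolated)
Conditions: O2, tetraphenylporphyrin (cat.), visible light, CH2Cl2, 0 °C; then Ac2O, pyridine, DMAP (cat.), 0 °C → rt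
Reagents that add atoms: oxygen, O=O; acetic anhydride, CC(=O)OC(C)=O
Why: Schenck ene reaction in which singlet oxygen should abstract hydrogen from the methyl group on the crowded alkene face (abstraction at C10 is disfavoured next to the quaternary carbon); Ac2O/pyridine then dehydrates the secondary allylic hydroperoxide (Kornblum–DeLaMare type) to the isopropenyl ketone and acetylates the primary alcohol.

Step 10
Reactants: 17 iodo enone acetate
Product: 18 (2S,6R)-6-[(1R,4S,5S)-4,8-dimethyl-9-oxospiro[4.5]decan-1-yl]-2-methylheptyl acetate (C8 epimers)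
Conditions: (Me3Si)3SiH (syringe pump), AIBN (cat.), toluene (0.01 M), 85 °C
Reagents that add atoms: none
Why: The silyl radical abstracts iodine from the neopentyl iodide; the primary C6 radical, held next to the acceptor by the quaternary C5, adds to the unsubstituted β-carbon C7 of the isopropenyl ketone, and the tertiary α-keto radical at C8 takes hydrogen from the silane to carry the chain. The closest known reaction type is the intramolecular Giese reaction, a tin- or silane-mediated conjugate radical cyclization onto a vinyl ketone. Ring B closes in the 6-endo-trig mode, because the 5-exo alternative would require attack at the fully substituted, electron-poor α-carbon C8 and is disfavoured by both sterics and polarity. The only new stereocentre, C8, arises from unselective hydrogen transfer and is of no consequence since step 11 makes it sp2; the spiro centre C5 is already fixed. The step needs cyclization to outrun direct reduction of the C6 radical, which the slow hydrogen donor at high dilution and the gem-dialkyl effect of C5 should secure.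

Step 11
Reactants: 18 spiro ketone
Product: 19 (2S,6R)-6-[(1R,4S,5S)-4,8-dimethyl-9-oxospiro[4.5]dec-7-en-1-yl]-2-methylheptyl acetate
Conditions: IBX, DMSO–fluorobenzene, 70 °C
Reagents that add atoms: none
Why: IBX dehydrogenation of the ketone through its enol can only occur on the C8–C7 side, because C10 is attached to the quaternary C5 that has no hydrogen, and the endocyclic trisubstituted enone should be favoured over the exocyclic isomer; the C8 stereocentre is removed.

Step 12
Reactants: 19 spiro enone
Product: 20 (2S,6R)-6-[(1R,4S,5S,9S)-9-hydroxy-4,8-dimethylspiro[4.5]dec-7-en-1-yl]-2-methylheptyl acetate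
Conditions: (R)-2-butyl-CBS-oxazaborolidine (20 mol%), catecholborane, toluene, −78 °C
Reagents that add atoms: none
Why: Corey–Bakshi–Shibata reduction with 1,2-hydride delivery to the enone carbonyl, the α-methylalkenyl side acting as the large group, so that the (R)-catalyst should give the (9S) carbinol under reagent control; the acetate is not touched by catecholborane at −78 °C.

Compound list
1 | (4aS,7S,7aR)-nepetalactone (cis,trans-nepetalactone) | C[C@H]1CC[C@H]2[C@@H]1C(=O)OC=C2C | starting material
2 | (4S,4aR,7S,7aR)-dihydronepetalactone | C[C@H]1CC[C@H]2[C@@H]1C(=O)OC[C@H]2C | intermediate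
3 | prenyl bromide (1-bromo-3-methylbut-2-ene) | CC(C)=CCBr | starting material
4 | lithium enolate of 2 | C[C@H]1CC[C@H]2C1=C([O-])OC[C@H]2C.[Li+] | intermediate
5 | (4S,4aR,7S,7aR)-4,7-dimethyl-7a-(3-methylbut-2-en-1-yl)hexahydrocyclopenta[c]pyran-1(3H)-one | C[C@H]1CC[C@H]2[C@]1(CC=C(C)C)C(=O)OC[C@H]2C | intermediate
6 | (S)-2-[(1R,2R,3S)-2-(hydroxymethyl)-3-methyl-2-(3-methylbut-2-en-1-yl)cyclopentyl]propan-1-ol | C[C@H]1CC[C@H]([C@H](C)CO)[C@@]1(CO)CC=C(C)C | intermediate
7 | (1R,2R,3S)-2-(iodomethyl)-1-[(S)-1-iodopropan-2-yl]-3-methyl-2-(3-methylbut-2-en-1-yl)cyclopentane | C[C@H]1CC[C@H]([C@H](C)CI)[C@@]1(CI)CC=C(C)C | intermediate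
8 | (R)-3-bromo-2-methylpropan-1-ol | OC[C@@H](C)CBr | starting material
9 | (R)-(3-bromo-2-methylpropoxy)(tert-butyl)dimethylsilane | CC(C)(C)[Si](C)(C)OC[C@@H](C)CBr | intermediate
10 | (R)-[3-((tert-butyldimethylsilyl)oxy)-2-methylpropyl]magnesium bromide | CC(C)(C)[Si](C)(C)OC[C@@H](C)C[Mg]Br | intermediate
11 | (S)-4-((tert-butyldimethylsilyl)oxy)-3-methylbutan-1-ol | CC(C)(C)[Si](C)(C)OC[C@@H](C)CCO | intermediate
12 | (S)-(4-bromo-2-methylbutoxy)(tert-butyl)dimethylsilane | CC(C)(C)[Si](C)(C)OC[C@@H](C)CCBr | intermediate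
13 | (S)-[4-((tert-butyldimethylsilyl)oxy)-3-methylbutyl]magnesium bromide | CC(C)(C)[Si](C)(C)OC[C@@H](C)CC[Mg]Br | intermediate
14 | tert-butyl{[(2S,6R)-6-[(1R,2R,3S)-2-(iodomethyl)-3-methyl-2-(3-methylbut-2-en-1-yl)cyclopentyl]-2-methylheptyl]oxy}dimethylsilane | C[C@H]1CC[C@H]([C@H](C)CCC[C@H](C)CO[Si](C)(C)C(C)(C)C)[C@@]1(CI)CC=C(C)C | intermediate
15 | (2S,6R)-6-[(1R,2R,3S)-2-(iodomethyl)-3-methyl-2-(3-methylbut-2-en-1-yl)cyclopentyl]-2-methylheptan-1-ol | C[C@H]1CC[C@H]([C@H](C)CCC[C@H](C)CO)[C@@]1(CI)CC=C(C)C | intermediate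
16 | (2S,6R)-6-[(1R,2R,3S)-2-(2-hydroperoxy-3-methylbut-3-en-1-yl)-2-(iodomethyl)-3-methylcyclopentyl]-2-methylheptan-1-ol (both epimers at the hydroperoxide carbon) | C[C@H]1CC[C@H]([C@H](C)CCC[C@H](C)CO)[C@@]1(CI)CC(OO)C(C)=C | intermediate
17 | (2S,6R)-6-[(1R,2R,3S)-2-(iodomethyl)-3-methyl-2-(3-methyl-2-oxobut-3-en-1-yl)cyclopentyl]-2-methylheptyl acetate | C[C@H]1CC[C@H]([C@H](C)CCC[C@H](C)COC(C)=O)[C@@]1(CI)CC(=O)C(C)=C | intermediate
18 | (2S,6R)-6-[(1R,4S,5S)-4,8-dimethyl-9-oxospiro[4.5]decan-1-yl]-2-methylheptyl acetate (C8 epimers) | C[C@H]1CC[C@H]([C@H](C)CCC[C@H](C)COC(C)=O)[C@]12CCC(C)C(=O)C2 | intermediate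
19 | (2S,6R)-6-[(1R,4S,5S)-4,8-dimethyl-9-oxospiro[4.5]dec-7-en-1-yl]-2-methylheptyl acetate | C[C@H]1CC[C@H]([C@H](C)CCC[C@H](C)COC(C)=O)[C@]12CC=C(C)C(=O)C2 | intermediate
20 | (2S,6R)-6-[(1R,4S,5S,9S)-9-hydroxy-4,8-dimethylspiro[4.5]dec-7-en-1-yl]-2-methylheptyl acetate | CC(=O)OC[C@@H](C)CCC[C@@H](C)[C@H]1CC[C@H](C)[C@@]12CC=C(C)[C@@H](O)C2 | target

Total step count: 12. Longest linear sequence: 9 steps (steps 1–4 and 8–12, from nepetalactone).

Steps most likely to fail

Step 4. The alkoxyphosphonium ion formed first at the unhindered CH2 may be captured by the neighbouring C6 hydroxyl, closing the bicyclic tetrahydropyran, and iodide displacement at the neopentyl carbon may stall. The fallback sets out from diol 6 and differentiates the two hydroxyls before any leaving group is made. Pivaloyl chloride in pyridine at 0 °C should acylate only the unhindered hydroxyl to give the mono-pivalate F1. Tf2O/pyridine at −78 °C then converts the neopentyl hydroxyl into the triflate F2, which NaI in DMF should displace to the iodo pivalate F3. iBu2AlH at −78 °C removes the pivalate to give the iodo alcohol F4. A room-temperature Appel iodination (PPh3, I2, imidazole), now without a neighbouring hydroxyl, comes back to the route at diiodide 7.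

Step 2. C-alkylation of the hindered ring-fusion enolate by the γ,γ-disubstituted allylic bromide may be too slow, so that O-alkylation or proton transfer takes over. The fallback sets out from lactone 2: the same enolate is alkylated with the smaller allyl bromide to the 7a-allyl lactone F5. Cross-metathesis of its terminal alkene with 2-methyl-2-butene (second-generation Grubbs catalyst, CH2Cl2, 40 °C) then builds the prenyl group and comes back at lactone 5.

Step 9. The ene reaction may abstract hydrogen at C10 instead of the methyl group, giving the tertiary hydroperoxide that cannot be dehydrated to the enone. The fallback sets out from iodo alcohol 15 and builds the enone by carbonyl addition. Acetylation (Ac2O, pyridine) gives the acetate F6. Ozonolysis of the prenyl alkene (O3, CH2Cl2, −78 °C; then PPh3) gives the aldehyde F7. Isopropenylmagnesium bromide in THF at −78 °C should add to the aldehyde in preference to the acetate to give the allylic alcohol F8 as both epimers. Dess–Martin periodinane oxidation comes back at enone 17.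

Further compounds
F1 | step 4 | (S)-2-[(1R,2R,3S)-2-(hydroxymethyl)-3-methyl-2-(3-methylbut-2-en-1-yl)cyclopentyl]propyl pivalate | C[C@H]1CC[C@H]([C@H](C)COC(=O)C(C)(C)C)[C@@]1(CO)CC=C(C)C
F2 | step 4 | (S)-2-[(1R,2R,3S)-3-methyl-2-(3-methylbut-2-en-1-yl)-2-(((trifluoromethylsulfonyl)oxy)methyl)cyclopentyl]propyl pivalate | C[C@H]1CC[C@H]([C@H](C)COC(=O)C(C)(C)C)[C@@]1(COS(=O)(=O)C(F)(F)F)CC=C(C)C
F3 | step 4 | (S)-2-[(1R,2R,3S)-2-(iodomethyl)-3-methyl-2-(3-methylbut-2-en-1-yl)cyclopentyl]propyl pivalate | C[C@H]1CC[C@H]([C@H](C)COC(=O)C(C)(C)C)[C@@]1(CI)CC=C(C)C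
F4 | step 4 | (S)-2-[(1R,2R,3S)-2-(iodomethyl)-3-methyl-2-(3-methylbut-2-en-1-yl)cyclopentyl]propan-1-ol | C[C@H]1CC[C@H]([C@H](C)CO)[C@@]1(CI)CC=C(C)C
F5 | step 2 | (4S,4aR,7S,7aR)-7a-allyl-4,7-dimethylhexahydrocyclopenta[c]pyran-1(3H)-one | C[C@H]1CC[C@H]2[C@]1(CC=C)C(=O)OC[C@H]2C
F6 | step 9 | (2S,6R)-6-[(1R,2R,3S)-2-(iodomethyl)-3-methyl-2-(3-methylbut-2-en-1-yl)cyclopentyl]-2-methylheptyl acetate | C[C@H]1CC[C@H]([C@H](C)CCC[C@H](C)COC(C)=O)[C@@]1(CI)CC=C(C)C
F7 | step 9 | (2S,6R)-6-[(1R,2R,3S)-2-(iodomethyl)-3-methyl-2-(2-oxoethyl)cyclopentyl]-2-methylheptyl acetate | C[C@H]1CC[C@H]([C@H](C)CCC[C@H](C)COC(C)=O)[C@@]1(CI)CC=O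
F8 | step 9 | (2S,6R)-6-[(1R,2R,3S)-2-(2-hydroxy-3-methylbut-3-en-1-yl)-2-(iodomethyl)-3-methylcyclopentyl]-2-methylheptyl acetate (both carbinol epimers) | C[C@H]1CC[C@H]([C@H](C)CCC[C@H](C)COC(C)=O)[C@@]1(CI)CC(O)C(C)=C
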